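Readings and results are calculated from invented constants, noise included.

I decided to follow the starting material left, not the target made.

| flask | starting material | coupling partner | free catalyst | added ligand | remark | time |
|---|---|---|---|---|---|---|
| Monday's | 0.050 M | 0.20 M | 0.12 mM | 0.35 mM | run made earlier |  |
| Thursday's | 0.050 M | 0.20 M | 0.12 mM | 0.43 mM | run made earlier |  |
| east | 0.050 M | 0.200 M | 0.12 mM | 0.25 mM |  | 15 h |
| south-west | 0.050 M | 0.200 M | 0.12 mM | 0.30 mM |  | 15 h |
| south | 0.050 M | 0.200 M | 0.12 mM | 0.50 mM |  | 15 h |

| run | time / h | target / % | starting material / % |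
|---|---|---|---|
| Monday's | 1.00 | 3.1 | 96.1 |
| Monday's | 2.50 | 6.7 | 91.5 |
| Monday's | 5.00 | 13.5 | 86.6 |
| Monday's | 8.00 | 21.2 | 78.5 |
| Monday's | 10.0 | 23.8 | 74.6 |
| Thursday's | 1.00 | 3.2 | 95.1 |
| Thursday's | 2.50 | 9.2 | 92.0 |
| Thursday's | 5.00 | 12.4 | 84.5 |
| Thursday's | 8.00 | 20.3 | 77.2 |
| Thursday's | 10.0 | 24.0 | 74.6 |

(each reading ± 1 percentage point)

* amount of target at the end, in percent of the starting material charged for east, south-west, south, in this order
* how the row runs (rises, then falls / rises all the way / hardly changes / falls, then rises / falls all the way)

- "hardly changes" means that all values lie within two and a half points (for a concentration: within two and a half percent of the largest)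

The coupling partner stood at 0.200 M, more than the 0.050 M of starting material. So I took starting material as the limiting reagent and treated its loss as pseudo-first-order. Monday's run left 74.6% at 10.0 h, which gives 0.0293 h⁻¹. That is the loss constant k_L: minus the natural logarithm of the fraction of starting material left, divided by the time.

Thursday's run, with 0.43 mM of added ligand against Monday's 0.35 mM, left 74.6% at the same time, so both runs gave one k_L. But each reading is good to 1 percentage point, and the new flasks reach 0.25 mM and 0.50 mM, outside that span.

In Monday's run, target and starting material summed to 98.4% at 10.0 h, so I counted the loss as target. My reckoning with k_L then left 64.4% at 15 h, which means 35.6% of target at each ligand charge.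

The forecast gave 34.5%, 34.5% and 34.5%, a row that hardly changes, a little lower than my figure. Its ground was this: “So added ligand has no visible effect at fixed free catalyst”.

The flasks gave 35.8%, 34.8% and 31.4%, a row that falls all the way.

    starting material + free catalyst → catalyst intermediate A (k = 1000 M⁻¹ h⁻¹)
    coupling partner + catalyst intermediate A → catalyst intermediate B (k = 31000 M⁻¹ h⁻¹)
    catalyst intermediate B ⇌ by-product + catalyst intermediate C (K = 3.10 M, k = 95.0 h⁻¹)
    catalyst intermediate C ⇌ free catalyst + target (K = 0.00770 M, k = 73.0 h⁻¹)
    free catalyst + added ligand ⇌ idle complex, settled at all times (K = 3600 M⁻¹)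

East kept 64% of its starting material unbound at 15.0 h, so its k_L was 0.0297 h⁻¹. South kept 68%, so its k_L was 0.0253 h⁻¹, lower than east's. In east at 5.77 h, free catalyst had a half-life of 1.0 min by its step with starting material, while catalyst intermediate B had 0.44 min by its forward step alone, a shorter time. In east at 7.50 h, free catalyst held 23.8% of the catalyst and catalyst intermediate B held 9.96%.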